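**Plan**

The quinone ring is numbered C1 (OMe), C2 (indol-3-yl), C3 (C=O), C4 (prenyl), C5 (indol-3-yl), C6 (C=O). The oxygens on C1 and C3 stand 1,3 to each other, as in a resorcinol monomethyl ether, and C6 lies para to C3. A vinylketene and an ynol ether deliver exactly this pattern, with C6-H as the one open ring position.
Retrosynthesis: the two N-H bonds are masked as N-Si and the C6 oxygen is removed, which leaves a phenol with C3-OH and C6-H. The central ring is then cut at C2-C3, C1-C6 and C3-C4 into a methoxy(indolyl)acetylene (C1-C2) and a vinylketene C3=C6-C5=C4, which is traced back to an alpha'-diazo enone through a Wolff rearrangement.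
The diazo enone is cut at C=N2 (diazo transfer to a methyl enone), at the C5-indole bond (Stille coupling) and at the propargylic C-C bond of a skipped enynol (but-3-yn-2-ol plus prenyl bromide). The ynol ether is cut at the C2-indole bond (Negishi coupling).
Forward: both indole bicycles are bought ready-made as 3-bromo-1-(triisopropylsilyl)indole. The enone chain is joined first, then the two fragments close the central six-membered ring, the only ring built, in one operation. Oxidation at C6 and desilylation finish the synthesis.
Stereochemistry: the target has no stereocentre and no stereogenic alkene. The only geometric element that matters is the E enone (acyl trans to the prenyl CH2). It is set by anti addition of H-Sn to the alkyne, kept by a retentive coupling and erased on aromatisation.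

Key step: step 8

Assumption: but-3-yn-2-ol is used as the racemate. The carbinol intermediates derived from it are racemic, and this centre is oxidised away in step 5.

**Step 1**
Reactants: 1 3-bromo-1-(triisopropylsilyl)indole
Product: 3 3-iodo-1-(triisopropylsilyl)indole, via 3-lithioindole 2 (not isolated)
Conditions: t-BuLi (2.1 equiv), THF, -78 °C; I2 (1.1 equiv), -78 to 0 °C; aq Na2S2O3 wash
Reagents that add atoms: iodine, [I][I]; tert-butyllithium, [Li]C(C)(C)C (lithium of 2 only)
Why: Bromine-lithium exchange followed by iodinolysis: the bulky N-silyl group shields C2, so the 3-lithio species should hold its position at -78 °C, and the iodide is wanted because both later palladium couplings should then run at room temperature.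

**Step 2**
Reactants: 4 but-3-yn-2-ol (racemic); 5 1-bromo-3-methylbut-2-ene (prenyl bromide)
Product: 6 7-methyloct-6-en-3-yn-2-ol (racemic)
Conditions: CuI (10 mol %), n-Bu4NBr (10 mol %), K2CO3 (1.5 equiv), DMF, 25 °C
Reagents that add atoms: none
Why: Copper-catalysed allylation of a terminal alkyne, a standard route to skipped enynes: the acetylide should displace bromide at the unhindered primary carbon of 5 to give the linear prenyl product, the free hydroxyl needs no protection, and the carbinol centre is carried as the racemate.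

**Step 3**
Reactants: 6 7-methyloct-6-en-3-yn-2-ol
Product: 7 (Z)-7-methyl-3-(tributylstannyl)octa-3,6-dien-2-ol (racemic; tin cis to C5H2)
Conditions: [Cp*RuCl]4 (1.25 mol %), Bu3SnH (1.1 equiv, slow addition), CH2Cl2, 25 °C
Reagents that add atoms: tributyltin hydride, CCCC[SnH](CCCC)CCCC
Why: Hydroxyl-directed ruthenium-catalysed trans-hydrostannation: a hydrogen bond from the propargylic OH to the chloride ligand should steer tin to the alkyne carbon next to the carbinol while H and Sn add anti, which places the carbinol carbon trans to the CH2 group, and the isolated trisubstituted alkene is not a substrate for this catalyst.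

**Step 4**
Reactants: 7 (Z)-7-methyl-3-(tributylstannyl)octa-3,6-dien-2-ol; 3 3-iodo-1-(triisopropylsilyl)indole
Product: 8 (E)-7-methyl-3-[1-(triisopropylsilyl)indol-3-yl]octa-3,6-dien-2-ol (racemic; indolyl cis to C5H2)
Conditions: Pd(PPh3)4 (10 mol %), copper thiophene-2-carboxylate (CuTC, 1.5 equiv), [n-Bu4N][Ph2PO2] (1.5 equiv), DMF, 25 °C
Reagents that add atoms: none
Why: Copper-assisted Stille coupling with retention of alkene geometry: the copper carboxylate speeds up transfer of the hindered alkenyl group, the phosphinate salt binds the tin residue, and the absence of fluoride and of base spares the N-Si bond and the skipped diene.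

**Step 5**
Reactants: 8 (E)-7-methyl-3-[1-(triisopropylsilyl)indol-3-yl]octa-3,6-dien-2-ol
Product: 9 (E)-7-methyl-3-[1-(triisopropylsilyl)indol-3-yl]octa-3,6-dien-2-one
Conditions: activated MnO2 (20 equiv), CH2Cl2, 25 °C
Reagents that add atoms: none
Why: Allylic alcohol oxidation with MnO2, neutral and heterogeneous, which should leave the silylindole, the alkene geometry and the doubly allylic CH2 untouched and removes the only stereocentre of this fragment.

**Step 6**
Reactants: 9 (E)-7-methyl-3-[1-(triisopropylsilyl)indol-3-yl]octa-3,6-dien-2-one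
Product: 11 (E)-1-diazo-7-methyl-3-[1-(triisopropylsilyl)indol-3-yl]octa-3,6-dien-2-one, via trifluoroacetyl ketone 10 (not isolated)
Conditions: LiN(SiMe3)2 (1.1 equiv), THF, -78 °C; CF3CO2CH2CF3 (1.2 equiv), -78 °C, 10 min; cold 5% aq HCl wash, crude 10 used at once; MsN3 (1.5 equiv), Et3N (1.5 equiv), H2O (1 equiv), MeCN, 25 °C
Reagents that add atoms: 2,2,2-trifluoroethyl trifluoroacetate, FC(F)(F)COC(=O)C(F)(F)F (trifluoroacetyl group of 10 only); methanesulfonyl azide, CS(=O)(=O)N=[N+]=[N-]
Why: Detrifluoroacetylative diazo transfer, the standard entry to alpha'-diazo enones where acylation of diazomethane by an enoyl chloride suffers from dipolar cycloaddition: the carbonyl-bound lithium amide should reach only the methyl group because the doubly allylic CH2 is held trans to the acyl group, and the activated 1,3-diketone then takes up N2 with loss of the trifluoroacetyl group under Et3N, a base too weak to pull the skipped diene into conjugation.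

**Step 7**
Reactants: 12 2-chloro-1,1-dimethoxyethane (chloroacetaldehyde dimethyl acetal); 3 3-iodo-1-(triisopropylsilyl)indole
Product: 15 3-(methoxyethynyl)-1-(triisopropylsilyl)indole, via lithium methoxyacetylide 13 (not isolated), via methoxyethynylzinc chloride 14 (not isolated)
Conditions: 12 (2 equiv), LiNEt2 (6.2 equiv, from Et2NH and n-BuLi), THF, 0 °C; ZnCl2 (4.2 equiv), 0 °C; 3 (1 equiv), Pd(PPh3)4 (5 mol %), THF, 25 °C; chromatography on Et3N-deactivated silica
Reagents that add atoms: lithium diethylamide, [Li]N(CC)CC (lithium of 13 only); zinc chloride, Cl[Zn]Cl (zinc and chlorine of 14 only)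
Why: Negishi alkynylation: the threefold action of the lithium amide on 12 (loss of methanol, loss of HCl, deprotonation) is an established source of lithium methoxyacetylide, alkoxyethynylzinc chlorides are known to couple with aryl iodides at room temperature without harm to the acid-sensitive ynol ether, and a methyl ynol ether has no beta-hydrogen for thermal retro-ene decay in step 8.

**Step 8**
Reactants: 11 (E)-1-diazo-7-methyl-3-[1-(triisopropylsilyl)indol-3-yl]octa-3,6-dien-2-one; 15 3-(methoxyethynyl)-1-(triisopropylsilyl)indole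
Product: 20 3-methoxy-6-(3-methylbut-2-enyl)-2,5-bis[1-(triisopropylsilyl)indol-3-yl]phenol, via vinylketene 16 (not isolated), via alkenylcyclobutenone 17 (not isolated), via dienylketene 18 (not isolated), via cyclohexadienone 19 (not isolated)
Conditions: 11 (1 equiv), 15 (1.3 equiv), degassed CH2Cl2 (0.1 M), hν (365 nm LED), 25 °C, until N2 evolution ends; solvent change to toluene, 110 °C
Reagents that add atoms: none
Why: Light expels N2 from 11 and the alkenyl group migrates (photochemical Wolff rearrangement) to give vinylketene 16, whose carbonyl carbon (future C3) is attacked by the indolyl-bearing, oxygen-activated carbon of 15 in a regioselective [2+2] cycloaddition that forms C2-C3 and C1-C6 and gives alkenylcyclobutenone 17. Light or the final heating opens 17 reversibly by 4-pi electrocyclic cleavage of the old ketene bond C3-C6 to dienylketene 18, and the rotamer with the alkenyl group turned inward closes the central six-membered ring by a 6-pi electrocyclisation (C3-C4) to cyclohexadienone 19, which enolises to phenol 20. This is the diazoketone version of the Danheiser benzannulation, known with alkoxy- and silyloxyalkynes as ketenophiles. The sp3 ring carbons of 17 (future C6) and 19 (C4) are transient racemic stereocentres that vanish on ring opening and on aromatisation, so no stereocontrol is needed. Regioselectivity (methoxy meta to OH, the free C6-H para to it) rests on the oxygen bound directly to the triple bond being a stronger donor than the more remote, silyl-damped indole nitrogen, as in the protonation of aryl ynol ethers at the aryl-bearing carbon. Chemoselectivity rests on the E geometry of 11, which holds the doubly allylic CH2 and the prenyl alkene on the far side of the ketene so that neither a 1,5-hydrogen shift nor an intramolecular [2+2] can compete, and on 365 nm light, which the diazo enone absorbs but the indole units do not.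

**Step 9**
Reactants: 20 3-methoxy-6-(3-methylbut-2-enyl)-2,5-bis[1-(triisopropylsilyl)indol-3-yl]phenol
Product: 21 3-methoxy-6-(3-methylbut-2-enyl)-2,5-bis[1-(triisopropylsilyl)indol-3-yl]-1,4-benzoquinone
Conditions: Co(salen) (20 mol %), O2 (1 atm), DMF, 25 °C
Reagents that add atoms: dioxygen, O=O
Why: Cobalt-salen-catalysed aerobic para-oxidation of a phenol: the aryloxyl radical can take up O2 only at C6, the single ring carbon that still bears hydrogen, both ortho positions are blocked against ortho-quinone formation and coupling, and the N-silyl groups shield the indoles from oxidation.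

**Step 10**
Reactants: 21 3-methoxy-6-(3-methylbut-2-enyl)-2,5-bis[1-(triisopropylsilyl)indol-3-yl]-1,4-benzoquinone
Product: 22 2,5-di(1H-indol-3-yl)-3-methoxy-6-(3-methylbut-2-enyl)-1,4-benzoquinone (CNP0506434.0)
Conditions: n-Bu4NF (2.4 equiv), AcOH (2.4 equiv), THF, 0 °C
Reagents that add atoms: none
Why: Fluoride-induced N-desilylation: the indole N-Si bond is cleaved quickly at 0 °C, and acetic acid buffers the fluoride so that neither hydrolysis of the vinylogous ester at C1 nor base-induced tautomerisation of the prenylquinone to a quinone methide should set in.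

**Compound list**

1 | 3-bromo-1-(triisopropylsilyl)indole | CC(C)[Si](C(C)C)(C(C)C)n1cc(Br)c2ccccc12 | starting material
2 | 3-lithio-1-(triisopropylsilyl)indole | [Li]c1cn([Si](C(C)C)(C(C)C)C(C)C)c2ccccc12 | intermediate
3 | 3-iodo-1-(triisopropylsilyl)indole | Ic1cn([Si](C(C)C)(C(C)C)C(C)C)c2ccccc12 | intermediate
4 | but-3-yn-2-ol (racemic) | CC(O)C#C | starting material
5 | 1-bromo-3-methylbut-2-ene | CC(C)=CCBr | starting material
6 | 7-methyloct-6-en-3-yn-2-ol (racemic) | CC(O)C#CCC=C(C)C | intermediate
7 | (Z)-7-methyl-3-(tributylstannyl)octa-3,6-dien-2-ol (racemic) | CC(O)/C([Sn](CCCC)(CCCC)CCCC)=C/CC=C(C)C | intermediate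
8 | (E)-7-methyl-3-[1-(triisopropylsilyl)indol-3-yl]octa-3,6-dien-2-ol (racemic) | CC(O)/C(c1cn([Si](C(C)C)(C(C)C)C(C)C)c2ccccc12)=C/CC=C(C)C | intermediate
9 | (E)-7-methyl-3-[1-(triisopropylsilyl)indol-3-yl]octa-3,6-dien-2-one | CC(=O)/C(c1cn([Si](C(C)C)(C(C)C)C(C)C)c2ccccc12)=C/CC=C(C)C | intermediate
10 | (E)-1,1,1-trifluoro-9-methyl-5-[1-(triisopropylsilyl)indol-3-yl]deca-5,8-diene-2,4-dione | FC(F)(F)C(=O)CC(=O)/C(c1cn([Si](C(C)C)(C(C)C)C(C)C)c2ccccc12)=C/CC=C(C)C | intermediate
11 | (E)-1-diazo-7-methyl-3-[1-(triisopropylsilyl)indol-3-yl]octa-3,6-dien-2-one | [N-]=[N+]=CC(=O)/C(c1cn([Si](C(C)C)(C(C)C)C(C)C)c2ccccc12)=C/CC=C(C)C | intermediate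
12 | 2-chloro-1,1-dimethoxyethane | COC(CCl)OC | starting material
13 | lithium methoxyacetylide | [Li]C#COC | intermediate
14 | methoxyethynylzinc chloride | Cl[Zn]C#COC | intermediate
15 | 3-(methoxyethynyl)-1-(triisopropylsilyl)indole | COC#Cc1cn([Si](C(C)C)(C(C)C)C(C)C)c2ccccc12 | intermediate
16 | (3Z)-7-methyl-3-[1-(triisopropylsilyl)indol-3-yl]octa-1,3,6-trien-1-one (ketenyl CH trans to C5H2) | O=C=C/C(c1cn([Si](C(C)C)(C(C)C)C(C)C)c2ccccc12)=C/CC=C(C)C | intermediate
17 | 3-methoxy-4-{(1Z)-5-methyl-1-[1-(triisopropylsilyl)indol-3-yl]hexa-1,4-dienyl}-2-[1-(triisopropylsilyl)indol-3-yl]cyclobut-2-en-1-one (racemic) | COC1=C(c2cn([Si](C(C)C)(C(C)C)C(C)C)c3ccccc23)C(=O)C1/C(c4cn([Si](C(C)C)(C(C)C)C(C)C)c5ccccc45)=C/CC=C(C)C | intermediate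
18 | (3E,5Z)-3-methoxy-9-methyl-2,5-bis[1-(triisopropylsilyl)indol-3-yl]deca-1,3,5,8-tetraen-1-one | O=C=C(c1cn([Si](C(C)C)(C(C)C)C(C)C)c2ccccc12)\C(OC)=C/C(c3cn([Si](C(C)C)(C(C)C)C(C)C)c4ccccc34)=C/CC=C(C)C | intermediate
19 | 3-methoxy-6-(3-methylbut-2-enyl)-2,5-bis[1-(triisopropylsilyl)indol-3-yl]cyclohexa-2,4-dien-1-one (racemic) | COC1=C(c2cn([Si](C(C)C)(C(C)C)C(C)C)c3ccccc23)C(=O)C(CC=C(C)C)C(c4cn([Si](C(C)C)(C(C)C)C(C)C)c5ccccc45)=C1 | intermediate
20 | 3-methoxy-6-(3-methylbut-2-enyl)-2,5-bis[1-(triisopropylsilyl)indol-3-yl]phenol | Oc1c(c2cn([Si](C(C)C)(C(C)C)C(C)C)c3ccccc23)c(OC)cc(c2cn([Si](C(C)C)(C(C)C)C(C)C)c3ccccc23)c1CC=C(C)C | intermediate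
21 | 3-methoxy-6-(3-methylbut-2-enyl)-2,5-bis[1-(triisopropylsilyl)indol-3-yl]-1,4-benzoquinone | COC1=C(c2cn([Si](C(C)C)(C(C)C)C(C)C)c3ccccc23)C(=O)C(CC=C(C)C)=C(c2cn([Si](C(C)C)(C(C)C)C(C)C)c3ccccc23)C1=O | intermediate
22 | 2,5-di(1H-indol-3-yl)-3-methoxy-6-(3-methylbut-2-enyl)-1,4-benzoquinone | COC1=C(c2c[nH]c3ccccc23)C(=O)C(CC=C(C)C)=C(c2c[nH]c3ccccc23)C1=O | target

**Count**

Total steps: 10.
Longest linear sequence: 8 steps (steps 2, 3, 4, 5, 6, 8, 9 and 10, starting from 4).

**Steps most likely to fail**

**Step 8.** Two things have to happen at once: the diazo enone must be photolysed in a solution full of other chromophores, and the short-lived ketene must be caught by a fully substituted, bulky alkyne. Slow capture would let ketene dimerisation and photodegradation of the ynol ether take over.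

The fallback keeps the same three ring bonds but separates the light-driven step from the cycloaddition and releases the ketene thermally by dehydrochlorination. It sets out from 11.
- Photochemical Wolff rearrangement in THF-H2O, where the solvent traps the ketene, should give (3Z)-7-methyl-3-[1-(triisopropylsilyl)indol-3-yl]octa-3,6-dienoic acid F1.
- 1-Chloro-N,N,2-trimethylpropenylamine in CH2Cl2 should convert it under neutral conditions into (3Z)-7-methyl-3-[1-(triisopropylsilyl)indol-3-yl]octa-3,6-dienoyl chloride F2.
- Slow addition of F2 to Et3N and an excess of 15 in toluene at 80 to 110 °C regenerates 16 at a low stationary concentration. Passage through 17, 18 and 19 as before brings the route back at 20.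

**Step 6.** A doubly allylic gamma-proton may be removed in competition with the methyl protons. The remote alkene could also migrate into conjugation during enolate formation or during the amine-mediated transfer.

The fallback avoids every strong base by moving to the acid oxidation level and acylating a diazomethane equivalent (Arndt-Eistert-type acylation). It sets out from 5.
- Coupling of 5 with propargyl alcohol as in step 2 gives 6-methylhept-5-en-2-yn-1-ol F3.
- Trans-hydrostannation as in step 3 should give (Z)-6-methyl-2-(tributylstannyl)hepta-2,5-dien-1-ol F4.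
- Coupling with 3 as in step 4 should give (E)-6-methyl-2-[1-(triisopropylsilyl)indol-3-yl]hepta-2,5-dien-1-ol F5.
- MnO2 should give (E)-6-methyl-2-[1-(triisopropylsilyl)indol-3-yl]hepta-2,5-dienal F6.
- Pinnick oxidation (NaClO2, NaH2PO4, large excess of 2-methylbut-2-ene, t-BuOH-H2O) should give (E)-6-methyl-2-[1-(triisopropylsilyl)indol-3-yl]hepta-2,5-dienoic acid F7.
- 1-Chloro-N,N,2-trimethylpropenylamine should give (E)-6-methyl-2-[1-(triisopropylsilyl)indol-3-yl]hepta-2,5-dienoyl chloride F8.
- Me3SiCHN2 in MeCN-THF at 0 °C, without amine, brings the route back at 11. The trisubstituted, aryl-shielded C=C should resist the dipolar cycloaddition that usually spoils this acylation.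

**Step 4.** Transfer of the alkenyl group from the hindered stannane may be slow. Protodestannylation and homocoupling of the iodide would then consume both partners.

The fallback swaps the polarity of the coupling. It sets out from 7.
- Iododestannylation with I2 in CH2Cl2 at -78 to 0 °C, with retention, should give (Z)-3-iodo-7-methylocta-3,6-dien-2-ol F9.
- MnO2 should give (Z)-3-iodo-7-methylocta-3,6-dien-2-one F10.
- In parallel, 1 is lithiated as in step 1 and treated with ZnCl2 to give [1-(triisopropylsilyl)indol-3-yl]zinc chloride F11.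
- Negishi coupling of F11 with the alpha-iodo enone F10 (Pd2(dba)3, P(2-furyl)3, THF, 25 °C), a well-tried reaction of alpha-iodo enones, brings the route back at 9.

**Further compounds**

F1 | step 8 | (3Z)-7-methyl-3-[1-(triisopropylsilyl)indol-3-yl]octa-3,6-dienoic acid | OC(=O)C/C(c1cn([Si](C(C)C)(C(C)C)C(C)C)c2ccccc12)=C/CC=C(C)C
F2 | step 8 | (3Z)-7-methyl-3-[1-(triisopropylsilyl)indol-3-yl]octa-3,6-dienoyl chloride | ClC(=O)C/C(c1cn([Si](C(C)C)(C(C)C)C(C)C)c2ccccc12)=C/CC=C(C)C
F3 | step 6 | 6-methylhept-5-en-2-yn-1-ol | OCC#CCC=C(C)C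
F4 | step 6 | (Z)-6-methyl-2-(tributylstannyl)hepta-2,5-dien-1-ol | OC/C([Sn](CCCC)(CCCC)CCCC)=C/CC=C(C)C
F5 | step 6 | (E)-6-methyl-2-[1-(triisopropylsilyl)indol-3-yl]hepta-2,5-dien-1-ol | OC/C(c1cn([Si](C(C)C)(C(C)C)C(C)C)c2ccccc12)=C/CC=C(C)C
F6 | step 6 | (E)-6-methyl-2-[1-(triisopropylsilyl)indol-3-yl]hepta-2,5-dienal | O=C/C(c1cn([Si](C(C)C)(C(C)C)C(C)C)c2ccccc12)=C/CC=C(C)C
F7 | step 6 | (E)-6-methyl-2-[1-(triisopropylsilyl)indol-3-yl]hepta-2,5-dienoic acid | OC(=O)/C(c1cn([Si](C(C)C)(C(C)C)C(C)C)c2ccccc12)=C/CC=C(C)C
F8 | step 6 | (E)-6-methyl-2-[1-(triisopropylsilyl)indol-3-yl]hepta-2,5-dienoyl chloride | ClC(=O)/C(c1cn([Si](C(C)C)(C(C)C)C(C)C)c2ccccc12)=C/CC=C(C)C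
F9 | step 4 | (Z)-3-iodo-7-methylocta-3,6-dien-2-ol | CC(O)/C(I)=C/CC=C(C)C
F10 | step 4 | (Z)-3-iodo-7-methylocta-3,6-dien-2-one | CC(=O)/C(I)=C/CC=C(C)C
F11 | step 4 | [1-(triisopropylsilyl)indol-3-yl]zinc chloride | Cl[Zn]c1cn([Si](C(C)C)(C(C)C)C(C)C)c2ccccc12
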